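**Plan**

- Ring names: in the flavanonol, ring A is the diacetoxy/dihydroxy benzo ring, ring C the pyranone and ring B the catechol; in the lignan, ring D is the guaiacyl ring that carries the biaryl bond and ring E the other one. The retrosynthesis first removes four acetates, then cuts the bond between C2 of ring C and C1′ of ring B, then the biaryl bond between ring B and ring D.
- Forward: (+)-pinoresinol is mono-iodinated and acetylated, joined to a silyl-masked 3-metallocatechol (Negishi) and desilylated. Separately, 5,7-dihydroxychromone is acetylated and epoxidised. Ring B then opens the oxirane at C2, and global deacetylation ends the route. No ring of the target is built: the furofuran comes from pinoresinol and ring C from the chromone.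
- Enabling feature: C2 of ring C is an acetal-type carbon bonded to ring oxygen O1. In the chromone 2,3-epoxide the strained oxirane C2–O bond is therefore the only one that can ionise, because C3 is alpha to the C4 carbonyl. The ring-B carbon to be bonded lies para to the C4′ hydroxyl, whose two ortho positions are blocked (C3′–OH and the C5′ biaryl bond).
- Stereochemistry: the four furofuran centres come unchanged from (+)-pinoresinol. C3 is set by the catalyst-controlled epoxidation. C2 is set by anti (inverting) opening of the oxirane, which gives the 2,3-trans (2R,3R) ring C.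

Key step: step 8

Assumption: (+)-pinoresinol is bought as the natural (1S,3aR,4S,6aR) enantiomer, whose furofuran configuration is that of the target; 3-bromocatechol and 5,7-dihydroxychromone are also purchased.

Assumption: the route is written for the enantiomer of the manganese salen catalyst that gives the (2R,3R) oxirane; a correlation experiment checks the sense.

**Step 1**
Reactants: 1 (+)-pinoresinol
Product: 2 (+)-5-iodopinoresinol
Conditions: NIS (0.8 equiv), DMF, −20 to 0 °C, dark; unreacted 1 recycled
Reagents that add atoms: N-iodosuccinimide, O=C1CCC(=O)N1I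
Why: Electrophilic aromatic iodination should occur ortho to the free phenol because the para position carries the furofuran carbon, and since the two guaiacyl rings of 1 are related by its twofold axis either ring gives the same mono-iodide, over-iodination being limited by the substoichiometric charge.

**Step 2**
Reactants: 2 (+)-5-iodopinoresinol
Product: 3 5-iodopinoresinol 4,4′-di-O-acetate
Conditions: Ac2O, pyridine, DMAP (catalytic), CH2Cl2, rt
Reagents that add atoms: acetic anhydride, CC(=O)OC(C)=O
Why: DMAP-catalysed O-acetylation (nucleophilic acyl substitution) should cap both phenols, so that the later arylzinc is not protonated and rings D and E are deactivated for the key step.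

**Step 3**
Reactants: 4 3-bromocatechol
Product: 5 1-bromo-2,3-bis(triisopropylsilyloxy)benzene
Conditions: TIPSOTf (2.4 equiv), 2,6-lutidine, CH2Cl2, 0 °C to rt
Reagents that add atoms: triisopropylsilyl triflate, CC(C)[Si](OS(=O)(=O)C(F)(F)F)(C(C)C)C(C)C
Why: Silyl ether formation with the silyl triflate and a hindered pyridine base should give a catechol mask that is stable to organometallic reagents and bulky enough to suppress oxygen-to-carbon silyl migration in the next step.

**Step 4**
Reactants: 5 1-bromo-2,3-bis(triisopropylsilyloxy)benzene; 3 5-iodopinoresinol 4,4′-di-O-acetate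
Product: 8 5-[2,3-bis(triisopropylsilyloxy)phenyl]pinoresinol 4,4′-di-O-acetate, via the aryllithium 6 (not isolated), via the arylzinc chloride 7 (not isolated)
Conditions: 5, n-BuLi, THF, −78 °C; ZnCl2, −78 °C to rt; then 3, Pd2(dba)3 (2 mol %), SPhos (8 mol %), THF, 50 °C
Reagents that add atoms: none
Why: Bromine–lithium exchange, transmetallation to zinc and Negishi coupling with a zerovalent palladium/SPhos catalyst should join the hindered aryl groups under base-free conditions that leave aryl acetates and silyl ethers intact; no stereocentre is formed and the di-ortho-substituted biaryl axis rotates freely.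

**Step 5**
Reactants: 8 5-[2,3-bis(triisopropylsilyloxy)phenyl]pinoresinol 4,4′-di-O-acetate
Product: 9 5-(2,3-dihydroxyphenyl)pinoresinol 4,4′-di-O-acetate
Conditions: TBAF (2.5 equiv), AcOH (3 equiv), THF, 0 °C
Reagents that add atoms: none
Why: Fluoride should cleave the two aryl O–Si bonds (desilylation) while the acetic acid buffer keeps the liberated catechol protonated, so that the aryl acetates neither cleave nor migrate to the neighbouring ring-B oxygen.

**Step 6**
Reactants: 10 5,7-dihydroxychromone
Product: 11 5,7-diacetoxychromone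
Conditions: Ac2O, pyridine, DMAP (catalytic), rt to 40 °C
Reagents that add atoms: acetic anhydride, CC(=O)OC(C)=O
Why: DMAP-catalysed acetylation should also reach the hydrogen-bonded C5 hydroxyl and turn ring A into an electron-poor, non-nucleophilic ring for the two steps that follow.

**Step 7**
Reactants: 11 5,7-diacetoxychromone
Product: 12 (2R,3R)-5,7-diacetoxy-2,3-epoxychroman-4-one
Conditions: Mn(salen)Cl [salen = N,N′-bis(3,5-di-tert-butylsalicylidene)-trans-1,2-cyclohexanediaminate] (5 mol %, enantiomer chosen to give the 2R,3R oxirane), DMDO in acetone (1.5 equiv), CH2Cl2, −20 °C; used at once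
Reagents that add atoms: dimethyldioxirane, CC1(C)OO1
Why: Jacobsen–Katsuki epoxidation of the cis-disubstituted C2=C3 bond of a 4H-chromen-4-one, a reaction type shown on isoflavones with dimethyldioxirane as terminal oxidant, should transfer oxygen from the oxo-manganese salen species to one enantiotopic face and so set C3 and C2 of the cis-fused oxirane under catalyst control.

**Step 8**
Reactants: 9 5-(2,3-dihydroxyphenyl)pinoresinol 4,4′-di-O-acetate; 12 (2R,3R)-5,7-diacetoxy-2,3-epoxychroman-4-one
Product: 13 tetra-O-acetyl target (ring A 5,7-diacetate and ring D/ring E 4,4′-diacetate of the target)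
Conditions: 12 (1.3 equiv), HFIP/CH2Cl2 (4:1), 4 Å molecular sieves, argon, 0 °C to rt
Reagents that add atoms: none
Why: Proposed new method: hexafluoroisopropanol should hydrogen-bond to the oxirane oxygen of 12 and loosen only the C2–O bond, because C2 is the acetal carbon next to ring oxygen O1 whereas C3 is alpha to the C4 carbonyl and cannot carry positive charge; the ring-B carbon of 9 para to the biaryl-flanked hydroxyl (C5 of the 3-arylcatechol) then attacks C2 in a loose SN2 fashion and rearomatises by proton loss, a Friedel–Crafts alkylation driven by strain release. The closest known reaction types are the fluoroalcohol-promoted stereospecific Friedel–Crafts opening of epoxides by phenols and other electron-rich arenes, the C-arylation of 1,2-anhydro sugars at the anomeric carbon, and the acid-mediated alcoholysis of chromone epoxides at C2. No ring is closed; the oxirane is opened. C3 keeps the configuration given in step 7 because its C–O bond is never broken, and C2 is set by backside attack anti to the departing oxygen, which gives the 2,3-trans (2R,3R) arrangement that is also the thermodynamically preferred diequatorial one. The step needs regioselectivity on the oxirane (C2 over C3, secured by the acetal versus alpha-keto character), site selectivity on the arene (ring B is the only ring with free hydroxyls, the attacked carbon is the only position para to a hydroxyl with two hydrogen neighbours, and rings A, D and E are deactivated as acetates), and it must outrun isomerisation of 12 to the 3-hydroxychromone, which the non-basic medium and the acetoxy-deactivated ring A are meant to slow.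

**Step 9**
Reactants: 13 tetra-O-acetyl target
Product: 14 CNP0226398.1 (target)
Conditions: K2CO3 (0.2 equiv), degassed MeOH/THF, argon, 0 °C, short contact; AcOH quench
Reagents that add atoms: none
Why: Base-catalysed transesterification (methanolysis) should remove the four aryl acetates under conditions cold, oxygen-free and brief enough that the 2,3-trans ring C neither opens at C2 nor is oxidised to the flavonol, the furofuran being inert to base.

**Compound list**

1 | (+)-pinoresinol, 4,4′-[(1S,3aR,4S,6aR)-tetrahydro-1H,3H-furo[3,4-c]furan-1,4-diyl]bis(2-methoxyphenol) | COc1cc([C@H]2OC[C@H]3[C@@H]2CO[C@@H]3c2cc(OC)c(O)cc2)ccc1O | starting material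
2 | (+)-5-iodopinoresinol (iodine ortho to the phenol of ring D) | COc1cc([C@H]2OC[C@H]3[C@@H]2CO[C@@H]3c2cc(OC)c(O)c(I)c2)ccc1O | intermediate
3 | 5-iodopinoresinol 4,4′-di-O-acetate | COc1cc([C@H]2OC[C@H]3[C@@H]2CO[C@@H]3c2cc(OC)c(OC(C)=O)c(I)c2)ccc1OC(C)=O | intermediate
4 | 3-bromocatechol (3-bromobenzene-1,2-diol) | Oc1cccc(Br)c1O | starting material
5 | 1-bromo-2,3-bis(triisopropylsilyloxy)benzene | Brc1cccc(O[Si](C(C)C)(C(C)C)C(C)C)c1O[Si](C(C)C)(C(C)C)C(C)C | intermediate
6 | 2,3-bis(triisopropylsilyloxy)phenyllithium | [Li]c1cccc(O[Si](C(C)C)(C(C)C)C(C)C)c1O[Si](C(C)C)(C(C)C)C(C)C | intermediate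
7 | [2,3-bis(triisopropylsilyloxy)phenyl]zinc chloride | Cl[Zn]c1cccc(O[Si](C(C)C)(C(C)C)C(C)C)c1O[Si](C(C)C)(C(C)C)C(C)C | intermediate
8 | 5-[2,3-bis(triisopropylsilyloxy)phenyl]pinoresinol 4,4′-di-O-acetate | COc1cc([C@H]2OC[C@H]3[C@@H]2CO[C@@H]3c2cc(OC)c(OC(C)=O)c(-c3cccc(O[Si](C(C)C)(C(C)C)C(C)C)c3O[Si](C(C)C)(C(C)C)C(C)C)c2)ccc1OC(C)=O | intermediate
9 | 5-(2,3-dihydroxyphenyl)pinoresinol 4,4′-di-O-acetate | COc1cc([C@H]2OC[C@H]3[C@@H]2CO[C@@H]3c2cc(OC)c(OC(C)=O)c(-c3cccc(O)c3O)c2)ccc1OC(C)=O | intermediate
10 | 5,7-dihydroxychromone (5,7-dihydroxy-4H-chromen-4-one) | O=c1ccoc2cc(O)cc(O)c12 | starting material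
11 | 5,7-diacetoxychromone | CC(=O)Oc1cc(OC(C)=O)c2c(c1)occc2=O | intermediate
12 | (2R,3R)-5,7-diacetoxy-2,3-epoxychroman-4-one [(1aR,7aR)-7-oxo-1a,7a-dihydro-7H-oxireno[2,3-b]chromene-4,6-diyl diacetate] | O=C1c2c(OC(C)=O)cc(OC(C)=O)cc2O[C@H]2O[C@@H]12 | intermediate
13 | tetra-O-acetyl target: (2R,3R)-5,7-diacetoxy-3-hydroxy-2-aryl-chroman-4-one whose ring B (3′,4′-dihydroxy) is bonded at C5′ to C5 of (+)-pinoresinol 4,4′-diacetate | COc1cc([C@H]2OC[C@H]3[C@@H]2CO[C@@H]3c2cc(OC)c(OC(C)=O)c(-c3cc([C@H]4Oc5cc(OC(C)=O)cc(OC(C)=O)c5C(=O)[C@@H]4O)cc(O)c3O)c2)ccc1OC(C)=O | intermediate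
14 | CNP0226398.1: (2R,3R)-3,5,7-trihydroxy-2-{3,4-dihydroxy-5-[(+)-pinoresinol-5-yl]phenyl}chroman-4-one | COc1cc([C@H]2OC[C@H]3[C@@H]2CO[C@@H]3c2cc(OC)c(O)c(-c3cc([C@H]4Oc5cc(O)cc(O)c5C(=O)[C@@H]4O)cc(O)c3O)c2)ccc1O | target

**Totals and risks**

Total step count: 9. Longest linear sequence: 6 (steps 1, 2, 4, 5, 8, 9).

Step 8 (proposed new method). The oxirane may isomerise to the 3-hydroxychromone faster than it is arylated, the catechol may be alkylated on oxygen, or another arene carbon may be attacked. The fallback makes the same bond by known conjugate-addition chemistry. It sets out from 8 and uses 11. Iridium-catalysed C–H borylation of 8 ([Ir(OMe)(cod)]2, 4,4′-di-tert-butyl-2,2′-bipyridine, B2pin2, THF, 60 °C) should occur at the only aryl C–H flanked by two hydrogens and give the ring-B pinacol boronate F1. NaIO4/NH4OAc in aqueous acetone should then give the boronic acid F2. Enantioselective conjugate addition of F2 to chromone 11 with Pd(OCOCF3)2, the t-BuPyOx enantiomer that delivers the 2S product, NH4PF6 and water in 1,2-dichloroethane at 60 °C should give the (2S)-flavanone F3. Soft enolisation (TMSOTf, Et3N, CH2Cl2, 0 °C) should give the trimethylsilyl enol ether F4, and Rubottom oxidation with DMDO anti to the C2 aryl group should give the trans-3-hydroxyflavanone bis-silyl ether F5. Desilylation of F5 with TBAF/AcOH comes back to the route at 13.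

Step 7. Facial selectivity of oxygen transfer to the electron-poor chromone may be low, and the oxirane may rearrange during isolation. The fallback replaces catalyst control by resolution. It sets out from 11: epoxidation with DMDO alone should give the racemic cis-epoxide F6, which is resolved by preparative HPLC on a chiral stationary phase. The (2R,3R) enantiomer is 12, where the route is rejoined, and the (2S,3S) antipode F7 is set aside.

Step 4. Silyl migration from oxygen to carbon in the aryllithium, or slow coupling of the two hindered partners, may erode the yield. The fallback avoids the aryllithium. It sets out from 5 and uses 2: Miyaura borylation of 5 (Pd(dppf)Cl2, B2pin2, KOAc, dioxane, 90 °C) should give the aryl pinacol boronate F8. Suzuki–Miyaura coupling of F8 with the free iodophenol 2 (Pd(OAc)2, SPhos, K3PO4, toluene/water, 70 °C) should give the biaryl diphenol F9. Acetylation of F9 (Ac2O, pyridine, DMAP) comes back to the route at 8.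

**Further compounds**

F1 | step 8 | ring-B pinacol boronate of 8 (boron at the carbon para to the inner silyloxy group) | COc1cc([C@H]2OC[C@H]3[C@@H]2CO[C@@H]3c2cc(OC)c(OC(C)=O)c(-c3cc(B4OC(C)(C)C(C)(C)O4)cc(O[Si](C(C)C)(C(C)C)C(C)C)c3O[Si](C(C)C)(C(C)C)C(C)C)c2)ccc1OC(C)=O
F2 | step 8 | corresponding ring-B boronic acid | COc1cc([C@H]2OC[C@H]3[C@@H]2CO[C@@H]3c2cc(OC)c(OC(C)=O)c(-c3cc(B(O)O)cc(O[Si](C(C)C)(C(C)C)C(C)C)c3O[Si](C(C)C)(C(C)C)C(C)C)c2)ccc1OC(C)=O
F3 | step 8 | (2S)-5,7-diacetoxyflavanone carrying the bis-silylated ring B and the pinoresinol diacetate | COc1cc([C@H]2OC[C@H]3[C@@H]2CO[C@@H]3c2cc(OC)c(OC(C)=O)c(-c3cc([C@H]4Oc5cc(OC(C)=O)cc(OC(C)=O)c5C(=O)C4)cc(O[Si](C(C)C)(C(C)C)C(C)C)c3O[Si](C(C)C)(C(C)C)C(C)C)c2)ccc1OC(C)=O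
F4 | step 8 | trimethylsilyl enol ether of F3 (C3=C4, 4-OSiMe3) | COc1cc([C@H]2OC[C@H]3[C@@H]2CO[C@@H]3c2cc(OC)c(OC(C)=O)c(-c3cc([C@H]4Oc5cc(OC(C)=O)cc(OC(C)=O)c5C(O[Si](C)(C)C)=C4)cc(O[Si](C(C)C)(C(C)C)C(C)C)c3O[Si](C(C)C)(C(C)C)C(C)C)c2)ccc1OC(C)=O
F5 | step 8 | (2R,3R)-3-hydroxyflavanone bis-silyl ether (13 with both ring-B hydroxyls as triisopropylsilyl ethers) | COc1cc([C@H]2OC[C@H]3[C@@H]2CO[C@@H]3c2cc(OC)c(OC(C)=O)c(-c3cc([C@H]4Oc5cc(OC(C)=O)cc(OC(C)=O)c5C(=O)[C@@H]4O)cc(O[Si](C(C)C)(C(C)C)C(C)C)c3O[Si](C(C)C)(C(C)C)C(C)C)c2)ccc1OC(C)=O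
F6 | step 7 | racemic cis-5,7-diacetoxy-2,3-epoxychroman-4-one | O=C1c2c(OC(C)=O)cc(OC(C)=O)cc2OC2OC12
F7 | step 7 | (2S,3S)-5,7-diacetoxy-2,3-epoxychroman-4-one | O=C1c2c(OC(C)=O)cc(OC(C)=O)cc2O[C@@H]2O[C@H]12
F8 | step 4 | 2-[2,3-bis(triisopropylsilyloxy)phenyl]-4,4,5,5-tetramethyl-1,3,2-dioxaborolane | CC(C)[Si](Oc1cccc(B2OC(C)(C)C(C)(C)O2)c1O[Si](C(C)C)(C(C)C)C(C)C)(C(C)C)C(C)C
F9 | step 4 | 5-[2,3-bis(triisopropylsilyloxy)phenyl]pinoresinol (free phenols) | COc1cc([C@H]2OC[C@H]3[C@@H]2CO[C@@H]3c2cc(OC)c(O)c(-c3cccc(O[Si](C(C)C)(C(C)C)C(C)C)c3O[Si](C(C)C)(C(C)C)C(C)C)c2)ccc1O
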